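**Retrosynthetic overview**

1. The route rests on the benzene ring of the coumarin (C4a, C5, C6, C7, C8, C8a). With O1 on C8a, the C1'–C2' side chain on C8 and OCH3 on C7, it is a 2-alkylresorcinol monomethyl ether, the pattern that a vinylketene and a methoxyalkyne assemble.
2. Key disconnection (benzene ring, formed first): C8a–C8, C6–C7 and C4a–C8a, leading back to cyclobut-2-en-1-one (C8a, C6, C5, C4a) and a methyl ynol ether (C8, C7) that already carries C1' and C2'.
3. Pyranone ring (formed second): ortho-formylation at C4a, then O-acylation and intramolecular Wittig reaction with Ph3P=C=C=O close O1–C2 and C3=C4.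
4. Ynol ether: Felkin–Anh addition of LiC≡COCH3 to (S)-3-methyl-2-(triethylsilyloxy)but-3-enal sets C1'; C2' comes from methyl (R)-glycerate acetonide; O1' is then silylated as its TBS ether.
5. O2' is carried as its SiEt3 ether and exchanged for the isovalerate only after the coumarin is closed. An ester at O2' would shift onto the propargylic alkoxide of the alkynylation and would be at risk in the basic work-up of the benzannulation. The O1' TBS group is removed last under acidic fluoride.

Key step: step 10

**Route**

Step 1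
Reactants: 1 methyl (R)-2,2-dimethyl-1,3-dioxolane-4-carboxylate
Product: 2 2-[(4R)-2,2-dimethyl-1,3-dioxolan-4-yl]propan-2-ol
Conditions: MeMgBr (2.5 equiv), THF, 0 °C to rt; aq NH4Cl
Reagents that add atoms: methylmagnesium bromide, C[Mg]Br
Why: Twofold Grignard addition to the ester should give the tertiary carbinol with the acetal-bearing stereocenter untouched.

Step 2
Reactants: 2 2-[(4R)-2,2-dimethyl-1,3-dioxolan-4-yl]propan-2-ol
Product: 3 (4S)-2,2-dimethyl-4-(prop-1-en-2-yl)-1,3-dioxolane
Conditions: SOCl2, pyridine, CH2Cl2, −10 to 0 °C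
Reagents that add atoms: none
Why: Base-induced dehydration of the tertiary alcohol should take one of the six methyl hydrogens in preference to the single hindered ring hydrogen on the oxygen-bearing carbon, giving the isopropenyl group as in dehydrations of hydroxyisopropyl groups next to ether oxygens; the descriptor changes from R to S only because the substituent priorities change.

Step 3
Reactants: 3 (4S)-2,2-dimethyl-4-(prop-1-en-2-yl)-1,3-dioxolane
Product: 4 (2S)-3-methylbut-3-ene-1,2-diol
Conditions: Dowex 50W (H+ form), MeOH–H2O (9:1), rt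
Reagents that add atoms: none
Why: Mild acid-catalysed hydrolysis of the isopropylidene acetal should free the diol without touching the allylic stereocenter.

Step 4
Reactants: 4 (2S)-3-methylbut-3-ene-1,2-diol
Product: 5 (2S)-3-methyl-1,2-bis(triethylsilyloxy)but-3-ene
Conditions: TESCl (2.4 equiv), imidazole, DMAP (cat.), CH2Cl2, 0 °C to rt
Reagents that add atoms: chlorotriethylsilane, CC[Si](Cl)(CC)CC
Why: Standard silylation of both hydroxyl groups sets up the selective oxidation of the primary silyl ether.

Step 5
Reactants: 5 (2S)-3-methyl-1,2-bis(triethylsilyloxy)but-3-ene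
Product: 6 (2S)-3-methyl-2-(triethylsilyloxy)but-3-enal
Conditions: (COCl)2, DMSO, CH2Cl2, −78 to −40 °C; i-Pr2NEt, −78 °C; cold pH 7 buffer; used crude at once
Reagents that add atoms: none
Why: Swern conditions are known to cleave and oxidise a primary triethylsilyl ether in one operation while a secondary one stays, and the hindered amine with cold neutral work-up should keep the allylic α-stereocenter from epimerising or the double bond from moving into conjugation.

Step 6
Reactants: 6 (2S)-3-methyl-2-(triethylsilyloxy)but-3-enal; 7 chloroacetaldehyde dimethyl acetal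
Product: 9 (3R,4S)-1-methoxy-5-methyl-4-(triethylsilyloxy)hex-5-en-1-yn-3-ol, via lithium methoxyacetylide 8 (not isolated)
Conditions: 7 (1.5 equiv), LiNEt2 (4.4 equiv, from Et2NH and n-BuLi), THF, 0 °C; then 6, −78 °C; aq NH4Cl at −78 °C; chromatography on Et3N-deactivated silica gel
Reagents that add atoms: none
Why: Two eliminations and a deprotonation of acetal 7 by the amide base give acetylide 8, which should add to the aldehyde in the polar Felkin–Anh mode, anti to the bulky non-chelating OSiEt3 group, setting C3 as R (3,4-anti), with the minor epimer removed by chromatography.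

Step 7
Reactants: 9 (3R,4S)-1-methoxy-5-methyl-4-(triethylsilyloxy)hex-5-en-1-yn-3-ol
Product: 10 (3R,4S)-3-(tert-butyldimethylsilyloxy)-1-methoxy-5-methyl-4-(triethylsilyloxy)hex-5-en-1-yne
Conditions: TBSCl, imidazole, DMAP (cat.), DMF, rt
Reagents that add atoms: tert-butyldimethylsilyl chloride, CC(C)(C)[Si](C)(C)Cl
Why: Silylation under basic conditions should protect the propargylic hydroxyl without exposing the acid-sensitive ynol ether to acid.

Step 8
Reactants: 11 3-oxocyclobutane-1-carboxylic acid
Product: 12 3-bromocyclobutan-1-one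
Conditions: HgO, Br2, MgSO4, CH2Cl2, reflux
Reagents that add atoms: bromine, BrBr
Why: The Cristol–Firth variant of the Hunsdiecker reaction should replace the carboxyl group by bromine through radical bromodecarboxylation.

Step 9
Reactants: 12 3-bromocyclobutan-1-one
Product: 13 cyclobut-2-en-1-one
Conditions: n-Bu3N, rt; product distilled at reduced pressure into a −78 °C trap and kept cold
Reagents that add atoms: none
Why: The β-bromo ketone should lose HBr to the amine base (E1cB) and the volatile strained enone is distilled from the salt as it forms.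

Step 10
Reactants: 13 cyclobut-2-en-1-one; 10 (3R,4S)-3-(tert-butyldimethylsilyloxy)-1-methoxy-5-methyl-4-(triethylsilyloxy)hex-5-en-1-yne
Product: 18 2-[(1R,2S)-1-(tert-butyldimethylsilyloxy)-3-methyl-2-(triethylsilyloxy)but-3-en-1-yl]-3-methoxyphenol, via vinylketene 14 (not isolated), via vinylcyclobutenone 15 (not isolated), via dienylketene 16 (not isolated), via cyclohexa-2,4-dienone 17 (not isolated)
Conditions: 13 (1.5 equiv, in two portions), toluene, sealed tube, 80 °C then 110 °C; crude product stirred with K2CO3, MeOH, 0 °C if any phenol has been esterified by the ketene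
Reagents that add atoms: none
Why: Thermal 4π opening of 13 gives vinylketene 14, whose ketene C=C adds [2+2] to the ynol ether (C8a–C8 and C6–C7) to give 15, which opens (4π) to dienylketene 16 and closes to dienone 17, and this tautomerises to phenol 18. The closest known reaction is the Danheiser benzannulation of cyclobutenones with alkoxyalkynes, which gives 2-substituted resorcinol monoethers. The benzene ring is closed by thermal disrotatory 6π-electrocyclization of 16 (C4a–C8a), and the four-membered ring of 15, closed by the [2+2] cycloaddition, is only a relay. No stereocenter of the product is made here: C4 of 15 forms as a mixture and is erased on ring opening, and C1' and C2' are spectators under neutral thermal conditions. The step needs the [2+2] regiochemistry in which the alkyne carbon β to the methoxy oxygen (the one bearing the side chain) bonds to the ketene carbonyl carbon, and the methoxy polarisation of the triple bond secures it, as it also makes the ketene choose the electron-rich alkyne over the isopropenyl group. A methyl ynol ether cannot lose an alkene by a retro-ene path, and the reversible opening of 15 should funnel both dienylketene geometries to 17.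

Step 11
Reactants: 18 2-[(1R,2S)-1-(tert-butyldimethylsilyloxy)-3-methyl-2-(triethylsilyloxy)but-3-en-1-yl]-3-methoxyphenol
Product: 20 3-[(1R,2S)-1-(tert-butyldimethylsilyloxy)-3-methyl-2-(triethylsilyloxy)but-3-en-1-yl]-2-hydroxy-4-methoxybenzaldehyde, via hydroxymethylphenol 19 (not isolated)
Conditions: MgCl2, Et3N, (CH2O)n, THF, reflux; cold aq citric acid
Reagents that add atoms: formaldehyde (as paraformaldehyde), C=O
Why: In this Casnati–Skattebøl formylation the magnesium phenoxide should deliver formaldehyde only to the ortho carbon, here C4a because C8 is substituted, giving 19, which a second formaldehyde oxidises by hydride transfer to the salicylaldehyde.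

Step 12
Reactants: 20 3-[(1R,2S)-1-(tert-butyldimethylsilyloxy)-3-methyl-2-(triethylsilyloxy)but-3-en-1-yl]-2-hydroxy-4-methoxybenzaldehyde
Product: 22 8-[(1R,2S)-1-(tert-butyldimethylsilyloxy)-3-methyl-2-(triethylsilyloxy)but-3-en-1-yl]-7-methoxy-2H-chromen-2-one, via aryl phosphoranylideneacetate 21 (not isolated)
Conditions: Ph3P=C=C=O (1.3 equiv), toluene, 90 °C
Reagents that add atoms: (triphenylphosphoranylidene)ketene (Bestmann ylide), O=C=C=P(c1ccccc1)(c1ccccc1)c1ccccc1
Why: The phenol O–H should add across the cumulated ylide to give ester ylide 21, whose intramolecular Wittig reaction with the ortho aldehyde can only give the cis alkene of the six-membered lactone (Bestmann coumarin synthesis), all under neutral conditions.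

Step 13
Reactants: 22 8-[(1R,2S)-1-(tert-butyldimethylsilyloxy)-3-methyl-2-(triethylsilyloxy)but-3-en-1-yl]-7-methoxy-2H-chromen-2-one
Product: 23 8-[(1R,2S)-1-(tert-butyldimethylsilyloxy)-2-hydroxy-3-methylbut-3-en-1-yl]-7-methoxy-2H-chromen-2-one
Conditions: PPTS, MeOH–CH2Cl2 (1:1), 0 °C to rt
Reagents that add atoms: none
Why: Acid-catalysed methanolysis should remove the triethylsilyl ether much faster than the more hindered and more robust benzylic tert-butyldimethylsilyl ether, and acidic conditions exclude silyl migration.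

Step 14
Reactants: 23 8-[(1R,2S)-1-(tert-butyldimethylsilyloxy)-2-hydroxy-3-methylbut-3-en-1-yl]-7-methoxy-2H-chromen-2-one; 24 isovaleryl chloride
Product: 25 (1R,2S)-1-(tert-butyldimethylsilyloxy)-1-(7-methoxy-2-oxo-2H-chromen-8-yl)-3-methylbut-3-en-2-yl 3-methylbutanoate
Conditions: pyridine, DMAP (cat.), CH2Cl2, 0 °C to rt
Reagents that add atoms: none
Why: DMAP-catalysed acylation of the only free hydroxyl should give the isovalerate at O2' with retention, since no alkoxide is formed that could move the neighbouring silyl group.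

Step 15
Reactants: 25 (1R,2S)-1-(tert-butyldimethylsilyloxy)-1-(7-methoxy-2-oxo-2H-chromen-8-yl)-3-methylbut-3-en-2-yl 3-methylbutanoate
Product: 26 (1R,2S)-1-hydroxy-1-(7-methoxy-2-oxo-2H-chromen-8-yl)-3-methylbut-3-en-2-yl 3-methylbutanoate
Conditions: HF·pyridine, pyridine, THF, 0 °C to rt
Reagents that add atoms: none
Why: Buffered acidic fluoride should cleave the benzylic silyl ether without forming an alkoxide, so the isovalerate cannot shift from O2' to O1' and neither stereocenter is disturbed.

**Compound list**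

1 | methyl (R)-2,2-dimethyl-1,3-dioxolane-4-carboxylate | COC(=O)[C@H]1COC(C)(C)O1 | starting material
2 | 2-[(4R)-2,2-dimethyl-1,3-dioxolan-4-yl]propan-2-ol | CC(C)(O)[C@H]1COC(C)(C)O1 | intermediate
3 | (4S)-2,2-dimethyl-4-(prop-1-en-2-yl)-1,3-dioxolane | C=C(C)[C@H]1COC(C)(C)O1 | intermediate
4 | (2S)-3-methylbut-3-ene-1,2-diol | C=C(C)[C@H](O)CO | intermediate
5 | (2S)-3-methyl-1,2-bis(triethylsilyloxy)but-3-ene | C=C(C)[C@H](O[Si](CC)(CC)CC)CO[Si](CC)(CC)CC | intermediate
6 | (2S)-3-methyl-2-(triethylsilyloxy)but-3-enal | C=C(C)[C@H](O[Si](CC)(CC)CC)C=O | intermediate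
7 | chloroacetaldehyde dimethyl acetal (2-chloro-1,1-dimethoxyethane) | COC(CCl)OC | starting material
8 | lithium methoxyacetylide | [Li]C#COC | intermediate
9 | (3R,4S)-1-methoxy-5-methyl-4-(triethylsilyloxy)hex-5-en-1-yn-3-ol | C=C(C)[C@H](O[Si](CC)(CC)CC)[C@H](O)C#COC | intermediate
10 | (3R,4S)-3-(tert-butyldimethylsilyloxy)-1-methoxy-5-methyl-4-(triethylsilyloxy)hex-5-en-1-yne | C=C(C)[C@H](O[Si](CC)(CC)CC)[C@H](O[Si](C)(C)C(C)(C)C)C#COC | intermediate
11 | 3-oxocyclobutane-1-carboxylic acid | O=C1CC(C1)C(=O)O | starting material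
12 | 3-bromocyclobutan-1-one | O=C1CC(Br)C1 | intermediate
13 | cyclobut-2-en-1-one | O=C1C=CC1 | intermediate
14 | buta-1,3-dien-1-one (vinylketene) | C=CC=C=O | intermediate
15 | 2-[(1R,2S)-1-(tert-butyldimethylsilyloxy)-3-methyl-2-(triethylsilyloxy)but-3-en-1-yl]-4-ethenyl-3-methoxycyclobut-2-en-1-one (both C4 epimers) | C=C(C)[C@H](O[Si](CC)(CC)CC)[C@H](O[Si](C)(C)C(C)(C)C)C1=C(OC)C(C=C)C1=O | intermediate
16 | 2-[(1R,2S)-1-(tert-butyldimethylsilyloxy)-3-methyl-2-(triethylsilyloxy)but-3-en-1-yl]-3-methoxyhexa-1,3,5-trien-1-one (ketene carbon and vinyl group cis on C3=C4) | C=C(C)[C@H](O[Si](CC)(CC)CC)[C@H](O[Si](C)(C)C(C)(C)C)C(=C=O)/C(OC)=C\C=C | intermediate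
17 | 2-[(1R,2S)-1-(tert-butyldimethylsilyloxy)-3-methyl-2-(triethylsilyloxy)but-3-en-1-yl]-3-methoxycyclohexa-2,4-dien-1-one | C=C(C)[C@H](O[Si](CC)(CC)CC)[C@H](O[Si](C)(C)C(C)(C)C)C1=C(OC)C=CCC1=O | intermediate
18 | 2-[(1R,2S)-1-(tert-butyldimethylsilyloxy)-3-methyl-2-(triethylsilyloxy)but-3-en-1-yl]-3-methoxyphenol | C=C(C)[C@H](O[Si](CC)(CC)CC)[C@H](O[Si](C)(C)C(C)(C)C)c1c(OC)cccc1O | intermediate
19 | 2-[(1R,2S)-1-(tert-butyldimethylsilyloxy)-3-methyl-2-(triethylsilyloxy)but-3-en-1-yl]-6-(hydroxymethyl)-3-methoxyphenol | C=C(C)[C@H](O[Si](CC)(CC)CC)[C@H](O[Si](C)(C)C(C)(C)C)c1c(OC)ccc(CO)c1O | intermediate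
20 | 3-[(1R,2S)-1-(tert-butyldimethylsilyloxy)-3-methyl-2-(triethylsilyloxy)but-3-en-1-yl]-2-hydroxy-4-methoxybenzaldehyde | C=C(C)[C@H](O[Si](CC)(CC)CC)[C@H](O[Si](C)(C)C(C)(C)C)c1c(OC)ccc(C=O)c1O | intermediate
21 | 6-[(1R,2S)-1-(tert-butyldimethylsilyloxy)-3-methyl-2-(triethylsilyloxy)but-3-en-1-yl]-2-formyl-5-methoxyphenyl 2-(triphenylphosphoranylidene)acetate | C=C(C)[C@H](O[Si](CC)(CC)CC)[C@H](O[Si](C)(C)C(C)(C)C)c1c(OC)ccc(C=O)c1OC(=O)C=P(c1ccccc1)(c1ccccc1)c1ccccc1 | intermediate
22 | 8-[(1R,2S)-1-(tert-butyldimethylsilyloxy)-3-methyl-2-(triethylsilyloxy)but-3-en-1-yl]-7-methoxy-2H-chromen-2-one | C=C(C)[C@H](O[Si](CC)(CC)CC)[C@H](O[Si](C)(C)C(C)(C)C)c1c(OC)ccc2ccc(=O)oc12 | intermediate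
23 | 8-[(1R,2S)-1-(tert-butyldimethylsilyloxy)-2-hydroxy-3-methylbut-3-en-1-yl]-7-methoxy-2H-chromen-2-one | C=C(C)[C@H](O)[C@H](O[Si](C)(C)C(C)(C)C)c1c(OC)ccc2ccc(=O)oc12 | intermediate
24 | isovaleryl chloride (3-methylbutanoyl chloride) | CC(C)CC(=O)Cl | starting material
25 | (1R,2S)-1-(tert-butyldimethylsilyloxy)-1-(7-methoxy-2-oxo-2H-chromen-8-yl)-3-methylbut-3-en-2-yl 3-methylbutanoate | C=C(C)[C@H](OC(=O)CC(C)C)[C@H](O[Si](C)(C)C(C)(C)C)c1c(OC)ccc2ccc(=O)oc12 | intermediate
26 | (1R,2S)-1-hydroxy-1-(7-methoxy-2-oxo-2H-chromen-8-yl)-3-methylbut-3-en-2-yl 3-methylbutanoate | C=C(C)[C@H](OC(=O)CC(C)C)[C@H](O)c1c(OC)ccc2ccc(=O)oc12 | target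

**Step count**

Total: 15 steps. Longest linear sequence: 13 steps (steps 1–7 and 10–15); the cyclobutenone branch is 2 steps (8 and 9).

**Steps most likely to fail**

Step 10. Polymerisation of the parent cyclobutenone and acylation of the product phenol by the vinylketene may outrun a slow [2+2] addition to the hindered, doubly silyloxy-branched ynol ether. The fallback sets out from aldehyde 6 and comes back at phenol 18; the arene is bought and not built. 3-Methoxyphenol is protected with MOMCl and i-Pr2NEt as 1-methoxy-3-(methoxymethoxy)benzene F1. n-BuLi in THF at 0 °C lithiates the position between the two oxygens to give [2-methoxy-6-(methoxymethoxy)phenyl]lithium F2. Addition of this to 6 at −78 °C under Felkin–Anh control should give (1R,2S)-1-[2-methoxy-6-(methoxymethoxy)phenyl]-3-methyl-2-(triethylsilyloxy)but-3-en-1-ol F3. TBSOTf and 2,6-lutidine convert it into its tert-butyldimethylsilyl ether F4. TMSOTf and 2,2'-bipyridyl in CH2Cl2 at 0 °C, followed by water, remove the aryl MOM group without protic acid and should return 18.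

Step 6. Poor facial selectivity in the acetylide addition to the α-silyloxy aldehyde may leave too much of the C3 epimer. The fallback sets out from the C3-epimeric mixture of 9 and comes back at 9, replacing substrate control by reagent control. Oxidation with MnO2 in CH2Cl2 gives (4S)-1-methoxy-5-methyl-4-(triethylsilyloxy)hex-5-en-1-yn-3-one F5. Corey–Bakshi–Shibata reduction with the (S)-methyl oxazaborolidine and catecholborane in toluene at −78 °C, with the linear alkynyl group as the small substituent, should return the (3R) alcohol 9.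

Step 12. O-Acylation of the hindered, hydrogen-bonded phenol by the ylide may be too slow, so that the ylide is consumed by self-condensation before the ester ylide forms. The fallback sets out from 20 and comes back at 22, with intermolecular Z-selective olefination in place of O-acylation. Still–Gennari olefination with (CF3CH2O)2P(O)CH2CO2CH3, KN(SiMe3)2 (2.1 equiv) and 18-crown-6 in THF, −78 °C to rt, should give methyl (Z)-3-{3-[(1R,2S)-1-(tert-butyldimethylsilyloxy)-3-methyl-2-(triethylsilyloxy)but-3-en-1-yl]-2-hydroxy-4-methoxyphenyl}prop-2-enoate F6. Its phenoxide should close the lactone in the flask to give 22.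

**Further compounds**

F1 | step 10 | 1-methoxy-3-(methoxymethoxy)benzene | COCOc1cccc(OC)c1
F2 | step 10 | [2-methoxy-6-(methoxymethoxy)phenyl]lithium | [Li]c1c(OC)cccc1OCOC
F3 | step 10 | (1R,2S)-1-[2-methoxy-6-(methoxymethoxy)phenyl]-3-methyl-2-(triethylsilyloxy)but-3-en-1-ol | C=C(C)[C@H](O[Si](CC)(CC)CC)[C@H](O)c1c(OC)cccc1OCOC
F4 | step 10 | tert-butyl{[(1R,2S)-1-[2-methoxy-6-(methoxymethoxy)phenyl]-3-methyl-2-(triethylsilyloxy)but-3-en-1-yl]oxy}dimethylsilane | C=C(C)[C@H](O[Si](CC)(CC)CC)[C@H](O[Si](C)(C)C(C)(C)C)c1c(OC)cccc1OCOC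
F5 | step 6 | (4S)-1-methoxy-5-methyl-4-(triethylsilyloxy)hex-5-en-1-yn-3-one | C=C(C)[C@H](O[Si](CC)(CC)CC)C(=O)C#COC
F6 | step 12 | methyl (Z)-3-{3-[(1R,2S)-1-(tert-butyldimethylsilyloxy)-3-methyl-2-(triethylsilyloxy)but-3-en-1-yl]-2-hydroxy-4-methoxyphenyl}prop-2-enoate | C=C(C)[C@H](O[Si](CC)(CC)CC)[C@H](O[Si](C)(C)C(C)(C)C)c1c(OC)ccc(/C=C\C(=O)OC)c1O
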